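**Retrosynthetic overview**
1. Target 14 ⇐ silyl ether 13 (desilylation last; the tertiary carbinol is masked from step 2 onward).
2. The pyridone ring is the only ring formed (the benzene ring is bought). C4–C3 and N1–C2 are cut together: anthranilic Weinreb amide 8 + a 3-alkyl-1-lithio-1-methoxyallene as a C3(OMe)–C2–C1′ unit (new acylation/aza-annulation).
3. Alkoxyallene 7 ⇐ propargyl ether 6 (base isomerisation) ⇐ methyl propargyl ether acetylide + bromide 3.
4. Bromide 3 ⇐ methyl 11-bromoundecanoate + 2 MeMgBr (builds the CMe2–O terminus), then TES protection.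

Assumption: the target has no stereocentre, so the "single enantiomer" requirement sets no stereochemical task; the transient allene axis (7, 9, 12) and carbinol carbon (11) are racemic and disappear on aromatisation.

**Route**

Step 1
Reactants: 1 methyl 11-bromoundecanoate
Product: 2 12-bromo-2-methyldodecan-2-ol
Conditions: MeMgBr (2.4 equiv), THF, −20 → 0 °C; then H2O/sat. aq. NH4Cl
Reagents that add atoms: methylmagnesium bromide, C[Mg]Br
Why: Double Grignard addition to the ester gives the tertiary carbinol; the primary bromide is inert to MeMgBr at ≤0 °C without a metal catalyst; no stereocentre.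

Step 2
Reactants: 2 12-bromo-2-methyldodecan-2-ol
Product: 3 [(12-bromo-2-methyldodecan-2-yl)oxy]triethylsilane
Conditions: TESOTf (1.3 equiv), 2,6-lutidine (2 equiv), CH2Cl2, 0 °C
Reagents that add atoms: triethylsilyl trifluoromethanesulfonate, CC[Si](CC)(CC)OS(=O)(=O)C(F)(F)F
Why: Silyl triflate/lutidine silylation is the standard way to protect a hindered tertiary alcohol; the alkyl bromide is untouched.

Step 3
Reactants: 3 [(12-bromo-2-methyldodecan-2-yl)oxy]triethylsilane, 4 3-methoxyprop-1-yne (methyl propargyl ether)
Product: 6 triethyl[(15-methoxy-2-methylpentadec-13-yn-2-yl)oxy]silane, via lithium acetylide 5 (not isolated)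
Conditions: 4 (1.5 equiv), n-BuLi (1.4 equiv), THF, −78 °C; then 3, DMPU, NaI (10 mol%), −78 → 40 °C
Reagents that add atoms: none
Why: SN2 alkylation of a lithium acetylide with a primary bromide in a dipolar cosolvent; the TES ether is stable to the acetylide.

Step 4
Reactants: 6 triethyl[(15-methoxy-2-methylpentadec-13-yn-2-yl)oxy]silane
Product: 7 triethyl[(15-methoxy-2-methylpentadeca-13,14-dien-2-yl)oxy]silane (racemic allene axis)
Conditions: KOt-Bu (0.5 equiv), THF/DMSO 10:1, 0 → 20 °C, stopped at full conversion of 6 (1H NMR)
Reagents that add atoms: none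
Why: Base-catalysed propargyl–allenyl prototropic isomerisation (propargyl ether → alkoxyallene) by deprotonation at the OCH2 group and γ-reprotonation, driven by O–C=C conjugation.

Step 5
Reactants: 7 triethyl[(15-methoxy-2-methylpentadeca-13,14-dien-2-yl)oxy]silane, 8 2-amino-N-methoxy-N-methylbenzamide
Product: 13 3-methoxy-2-[12-methyl-12-(triethylsilyloxy)tridecyl]quinolin-4(1H)-one, via lithioallene 9 (not isolated), via lithium anilide 10 (not isolated), via tetrahedral adduct 11 (not isolated), via allenyl ketone 12 (not isolated)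
Conditions: 7 (1.3 equiv), n-BuLi (1.3 equiv), THF, −40 °C; 8 pre-treated with n-BuLi (1.0 equiv), THF, −78 °C; combine, −78 → −20 °C; then MeOH, −78 → 50 °C
Reagents that add atoms: none
Why: Proposed new method: a one-flask acylation/aza-annulation in which C-1 of the lithioallene (the site where lithiated alkoxyallenes attack hard electrophiles) adds to the Weinreb carbonyl to give chelated adduct 11, MeOH releases allenyl ketone 12, and LiOMe promotes intramolecular aza-Michael addition of the aniline nitrogen to the central allene carbon followed by exo-to-endo prototropy driven by aromatisation to the 4-quinolone, so the C4–C3 and N1–C2 bonds form with OMe fixed at C3 and the chain at C2; the closest known reaction types are the addition of lithiated alkoxyallenes to Weinreb amides to give α-alkoxy allenyl ketones and the base-mediated cyclisation of 2-aminophenyl ynones to 2-substituted 4-quinolones; no stereocentre is formed.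

Step 6
Reactants: 13 3-methoxy-2-[12-methyl-12-(triethylsilyloxy)tridecyl]quinolin-4(1H)-one
Product: 14 2-(12-hydroxy-12-methyltridecyl)-3-methoxyquinolin-4(1H)-one
Conditions: TBAF (3 equiv), THF, 40 °C; aq. work-up
Reagents that add atoms: none
Why: Fluoride-mediated cleavage of the Si–O bond (silyl ether deprotection) frees the tertiary alcohol under non-acidic conditions, so it cannot dehydrate; the NH-quinolone is inert.

**Compound list**
1 | methyl 11-bromoundecanoate | COC(=O)CCCCCCCCCCBr | starting material
2 | 12-bromo-2-methyldodecan-2-ol | CC(C)(O)CCCCCCCCCCBr | intermediate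
3 | [(12-bromo-2-methyldodecan-2-yl)oxy]triethylsilane | CC[Si](CC)(CC)OC(C)(C)CCCCCCCCCCBr | intermediate
4 | 3-methoxyprop-1-yne (methyl propargyl ether) | COCC#C | starting material
5 | (3-methoxyprop-1-yn-1-yl)lithium | COCC#C[Li] | intermediate (not isolated)
6 | triethyl[(15-methoxy-2-methylpentadec-13-yn-2-yl)oxy]silane | COCC#CCCCCCCCCCCC(C)(C)O[Si](CC)(CC)CC | intermediate
7 | triethyl[(15-methoxy-2-methylpentadeca-13,14-dien-2-yl)oxy]silane, racemic allene axis | COC=C=CCCCCCCCCCCC(C)(C)O[Si](CC)(CC)CC | intermediate
8 | 2-amino-N-methoxy-N-methylbenzamide | Nc1ccccc1C(=O)N(C)OC | starting material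
9 | [1-methoxy-14-methyl-14-(triethylsilyloxy)pentadeca-1,2-dien-1-yl]lithium, racemic axis | COC([Li])=C=CCCCCCCCCCCC(C)(C)O[Si](CC)(CC)CC | intermediate (not isolated)
10 | lithium {2-[methoxy(methyl)carbamoyl]phenyl}azanide | [Li]Nc1ccccc1C(=O)N(C)OC | intermediate (not isolated)
11 | lithium 1-[2-(lithioamino)phenyl]-2-methoxy-1-[methoxy(methyl)amino]-15-methyl-15-(triethylsilyloxy)hexadeca-2,3-dien-1-olate, stereoisomer mixture | [Li]Nc1ccccc1C(O[Li])(N(C)OC)C(OC)=C=CCCCCCCCCCCC(C)(C)O[Si](CC)(CC)CC | intermediate (not isolated)
12 | 1-(2-aminophenyl)-2-methoxy-15-methyl-15-(triethylsilyloxy)hexadeca-2,3-dien-1-one, racemic axis | Nc1ccccc1C(=O)C(OC)=C=CCCCCCCCCCCC(C)(C)O[Si](CC)(CC)CC | intermediate (not isolated)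
13 | 3-methoxy-2-[12-methyl-12-(triethylsilyloxy)tridecyl]quinolin-4(1H)-one | COc1c(CCCCCCCCCCCC(C)(C)O[Si](CC)(CC)CC)[nH]c2ccccc2c1=O | intermediate
14 | 2-(12-hydroxy-12-methyltridecyl)-3-methoxyquinolin-4(1H)-one | COc1c(CCCCCCCCCCCC(C)(C)O)[nH]c2ccccc2c1=O | target

**Step count**
Total steps: 6. Longest linear sequence: 6 (1 → 2 → 3 → 6 → 7 → 13 → 14); 4 and 8 are bought.

**Three steps most likely to fail, with fallbacks**

Step 5 (the proposed new annulation). Risks are attack through C-3 of the lithioallene, furan formation from 12, or butyl transfer to the Weinreb amide during the pre-deprotonation. The fallback uses known chemistry only; it sets out from bromide 3 and comes back at 13. Aniline and methyl 2-methoxy-3-oxobutanoate (both bought) are condensed (cat. p-TsOH, toluene, Dean–Stark) to methyl (2E)-3-anilino-2-methoxybut-2-enoate F1. Conrad–Limpach cyclisation of F1 (Ph2O, 250 °C) gives 3-methoxy-2-methylquinolin-4(1H)-one F2. The N,C-dianion of F2 (n-BuLi 2.2 equiv, THF, −78 → 0 °C, lateral lithiation of the 2-methyl group) is alkylated with 3 to give 13, which then goes through step 6.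

Step 4 (alkyne-to-allene isomerisation). Risks are over-isomerisation to the 1-methoxy-1,3-diene or a stalled equilibrium. The fallback sets out from 6 and comes back at 13 without isolating 7. Compound 6 is metalated at its OCH2 group (s-BuLi, THF, −78 °C) and the propargyl/allenyl lithium is acylated at the oxygen-bearing carbon by N-lithiated 8, giving 1-(2-aminophenyl)-2-methoxy-15-methyl-15-(triethylsilyloxy)hexadec-3-yn-1-one F3 (racemic). Its doubly activated C2–H lets LiOMe/MeOH isomerise it in the flask to allenyl ketone 12, which cyclises to 13 as in step 5.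

Step 3 (acetylide alkylation). Risks are slow SN2, E2, or propargylic metalation of the oxygenated acetylide on warming. The fallback sets out from 3 and comes back at 6, reversing the order of bond formation. Bromide 3 is treated with lithium acetylide–ethylenediamine complex (DMSO, 20 °C) to give triethyl[(2-methyltetradec-13-yn-2-yl)oxy]silane F4. F4 is deprotonated (n-BuLi, THF, −78 °C) and alkylated with chloromethyl methyl ether to give 6.

**Further compounds**
F1 | step 5 | methyl (2E)-3-anilino-2-methoxybut-2-enoate | COC(=O)/C(OC)=C(/C)Nc1ccccc1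
F2 | step 5 | 3-methoxy-2-methylquinolin-4(1H)-one | COc1c(C)[nH]c2ccccc2c1=O
F3 | step 4 | 1-(2-aminophenyl)-2-methoxy-15-methyl-15-(triethylsilyloxy)hexadec-3-yn-1-one (racemic) | Nc1ccccc1C(=O)C(OC)C#CCCCCCCCCCCC(C)(C)O[Si](CC)(CC)CC
F4 | step 3 | triethyl[(2-methyltetradec-13-yn-2-yl)oxy]silane | C#CCCCCCCCCCCC(C)(C)O[Si](CC)(CC)CC
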